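**Retrosynthetic overview**

1. The target is 2,4-dibromo-6-(2,3,5-tribromo-6-methoxyphenoxy)phenol: ring A carries C1 OAr, C2 OMe, C3 Br, C4 H, C5 Br, C6 Br; ring B carries C1' OAr, C2' OH, C3' Br, C5' Br; there is no stereocentre.
2. Feature the plan rests on: C3 to C6 of ring A (Br, H, Br, Br) are C5, C4, C3, C2 of 2,3,5-tribromothiophene with all three bromines in place, and the oxygenated pair C1–C2 is the O–CH=C(O)2 unit of one arm of dimethyl diglycolate, whose ether oxygen becomes the diaryl ether oxygen.
3. Last disconnection (ring B, C1'–C6' and C2'–C3'): bis-silyl ketene acetal of the ring A aryloxyacetic acid plus 3,5-dibromo-2-pyrone, with loss of CO2 and silanol.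
4. Key disconnection (ring A, C1–C6 and C2–C3): 2,3,5-tribromothiophene 1,1-dioxide plus the mono silyl ketene acetal of dimethyl diglycolate, with loss of SO2 and methanol.
5. Order of ring formation: ring A in step 3, ring B in step 7; no aryl–oxygen coupling is used anywhere.

Key step: step 3

Assumption: 3,5-dibromo-2-pyrone is treated as purchasable; it is otherwise one step from coumalic acid with NBS and LiOAc.
Remark: the sp3 centres of the not-isolated cycloadducts are drawn for one diastereomer of the racemate; they are erased on aromatisation and need no control.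

**Route**

Step 1
Reactants: 1 2,3,5-tribromothiophene
Product: 2 2,3,5-tribromothiophene 1,1-dioxide
Conditions: H2O2·urea, (CF3CO)2O, MeCN/CH2Cl2, 0 → 23 °C
Reagents that add atoms: trifluoroperacetic acid, OOC(=O)C(F)(F)F, made in the flask from hydrogen peroxide–urea (OO.NC(N)=O) and trifluoroacetic anhydride (O=C(OC(=O)C(F)(F)F)C(F)(F)F)
Why: Trifluoroperacetic acid is electrophilic enough to oxidise the sulfur of a halogen-deactivated thiophene twice (peracid S-oxidation to the sulfone), and bromine on both α-carbons should slow the [4+2] self-dimerisation that destroys less substituted thiophene dioxides.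

Step 2
Reactants: 3 dimethyl diglycolate
Product: 5 methyl 2-{[(Z)-2-(tert-butyldimethylsilyloxy)-2-methoxyethenyl]oxy}acetate, via lithium enolate 4 (not isolated)
Conditions: LiN(i-Pr)2 (1.0 equiv), THF, −78 °C; TBSCl, DMPU, −78 → 0 °C; pentane, filter
Reagents that add atoms: tert-butyldimethylsilyl chloride, CC(C)(C)[Si](C)(C)Cl
Why: Kinetic deprotonation of one CH2 of the symmetrical diester should give the lithium enolate chelated by the ether oxygen, and O-silylation with TBSCl in the presence of DMPU (silyl ketene acetal formation) fixes it as the Z acetal, one equivalent of base at −78 °C limiting Claisen condensation and double enolisation.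

Step 3
Reactants: 2 2,3,5-tribromothiophene 1,1-dioxide; 5 methyl 2-{[(Z)-2-(tert-butyldimethylsilyloxy)-2-methoxyethenyl]oxy}acetate
Product: 8 methyl 2-[2,3,5-tribromo-6-(tert-butyldimethylsilyloxy)phenoxy]acetate, via bridged sulfone adduct 6 (not isolated), via cyclohexadiene ketal 7 (not isolated)
Conditions: 5 (2 equiv), PhMe, 23 → 90 °C, N2 stream; PPTS (cat.) to finish the elimination
Reagents that add atoms: none
Why: The electron-poor sulfone diene 2 and the electron-rich alkene 5 should combine in a concerted but asynchronous inverse-demand [4+2] cycloaddition that forms C1–C6 and C2–C3 and closes ring A as the bridged sulfone 6, which loses SO2 cheletropically to diene 7, and 1,2-elimination of methanol (H from C1, OMe from C2) then makes the ring aromatic. The closest known reaction type is the Diels–Alder reaction of halogenated thiophene 1,1-dioxides with alkenes and enol ethers followed by extrusion of SO2. Ring A is closed by an intermolecular cycloaddition that makes both new C–C bonds in one event, and because C1 holds the only hydrogen of 7 and C2 holds both leaving groups, elimination across C1–C2 is the only way to an arene and both ring oxygens are kept. The sp3 centres of 6 and 7 are transient and erased, so no stereocontrol is needed. The selectivity required is regiochemical: the nucleophilic oxygen-bearing CH carbon of 5 must bond to the diene terminus flanked by the second C–Br (future C6), which is expected because this places the developing negative charge on bromine-bearing carbons and leaves the bulky acetal carbon to bond at the terminus next to C4–H; this orientation has not been tested on an unsymmetrical tribromide. Methanol should leave in preference to silanol because its oxygen is the more basic one under the mildly acidic conditions, and any material that loses silanol instead is already the methyl ether that step 4 makes, so both paths converge.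

Step 4
Reactants: 8 methyl 2-[2,3,5-tribromo-6-(tert-butyldimethylsilyloxy)phenoxy]acetate
Product: 10 methyl 2-(2,3,5-tribromo-6-methoxyphenoxy)acetate, via caesium phenolate 9 (not isolated)
Conditions: CsF, MeI, DMF, 23 °C
Reagents that add atoms: iodomethane, CI
Why: Fluoride cleaves the aryl silyl ether and the phenolate is methylated in the same flask by iodomethane (desilylative Williamson etherification), the electron-poor phenolate being too weak a nucleophile to displace methoxide from the neighbouring ester.

Step 5
Reactants: 10 methyl 2-(2,3,5-tribromo-6-methoxyphenoxy)acetate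
Product: 12 2-(2,3,5-tribromo-6-methoxyphenoxy)acetic acid, via lithium carboxylate 11 (not isolated)
Conditions: LiOH, THF/H2O, 0 → 23 °C; then 1 M HCl
Reagents that add atoms: lithium hydroxide, [Li+].[OH-]
Why: Saponification of an unhindered methyl ester by hydroxide, to which the aryl ethers and aryl bromides are inert at room temperature.

Step 6
Reactants: 12 2-(2,3,5-tribromo-6-methoxyphenoxy)acetic acid
Product: 15 1,1-bis(trimethylsilyloxy)-2-(2,3,5-tribromo-6-methoxyphenoxy)ethene, via trimethylsilyl ester 13 (not isolated), via lithium enolate 14 (not isolated)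
Conditions: TMSCl, Et3N, THF, 0 °C, filter; LiN(SiMe3)2, TMSCl, THF, −78 → 0 °C; pentane, filter, use crude
Reagents that add atoms: chlorotrimethylsilane, C[Si](C)(C)Cl
Why: The acid is O-silylated and the α-aryloxy silyl ester is then enolised by LiN(SiMe3)2 in the presence of TMSCl and trapped on oxygen (formation of a bis-silyl ketene acetal by enolate O-silylation), the hexamethyldisilazide being too weak a base to remove the ring A C4 hydrogen between two bromines, so bromine migration is not expected.

Step 7
Reactants: 15 1,1-bis(trimethylsilyloxy)-2-(2,3,5-tribromo-6-methoxyphenoxy)ethene; 16 3,5-dibromo-2-pyrone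
Product: 20 2,4-dibromo-6-(2,3,5-tribromo-6-methoxyphenoxy)phenol, via bicyclic lactone 17 (not isolated), via bis(silyloxy)cyclohexadiene 18 (not isolated), via aryl trimethylsilyl ether 19 (not isolated)
Conditions: 15 (1.5 equiv), PhMe, 80 → 110 °C; then 1 M HCl, THF, 23 °C
Reagents that add atoms: none
Why: Inverse-demand Diels–Alder reaction of a ketene acetal with a 2-pyrone, in which the nucleophilic aryloxy-bearing carbon should bond to the electrophilic C6 of the pyrone and the acetal carbon to C3 (the orientation expected for electron-rich alkenes with 3-bromo-2-pyrones), followed by retro-[4+2] loss of CO2, elimination of silanol across the only H–C–C–O pair (both acetal oxygens carry silicon, so a silyl ether results whichever leaves) and acid cleavage of the aryl silyl ether to the phenol with oxygen on C2' next to C3'–Br.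

**Compound list**

1 | 2,3,5-tribromothiophene | Brc1cc(Br)c(Br)s1 | starting material
2 | 2,3,5-tribromothiophene 1,1-dioxide | O=S1(=O)C(Br)=CC(Br)=C1Br | intermediate
3 | dimethyl diglycolate | COC(=O)COCC(=O)OC | starting material
4 | lithium (Z)-enolate of dimethyl diglycolate, chelated by the ether oxygen | COC(=O)CO/C=C(/OC)[O-].[Li+] | intermediate
5 | methyl 2-{[(Z)-2-(tert-butyldimethylsilyloxy)-2-methoxyethenyl]oxy}acetate | COC(=O)CO/C=C(/OC)O[Si](C)(C)C(C)(C)C | intermediate
6 | methyl 2-{[1,2,4-tribromo-5-(tert-butyldimethylsilyloxy)-5-methoxy-7-thiabicyclo[2.2.1]hept-2-en-6-yl]oxy}acetate 7,7-dioxide (racemic, one diastereomer drawn) | COC(=O)CO[C@@H]1[C@](OC)(O[Si](C)(C)C(C)(C)C)[C@]2(Br)C=C(Br)[C@@]1(Br)S2(=O)=O | intermediate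
7 | methyl 2-{[2,3,5-tribromo-6-(tert-butyldimethylsilyloxy)-6-methoxycyclohexa-2,4-dien-1-yl]oxy}acetate (racemic, ether oxygen and silyloxy cis) | COC(=O)CO[C@@H]1[C@](OC)(O[Si](C)(C)C(C)(C)C)C(Br)=CC(Br)=C1Br | intermediate
8 | methyl 2-[2,3,5-tribromo-6-(tert-butyldimethylsilyloxy)phenoxy]acetate | COC(=O)COc1c(Br)c(Br)cc(Br)c1O[Si](C)(C)C(C)(C)C | intermediate
9 | caesium 3,4,6-tribromo-2-(2-methoxy-2-oxoethoxy)phenolate | COC(=O)COc1c(Br)c(Br)cc(Br)c1[O-].[Cs+] | intermediate
10 | methyl 2-(2,3,5-tribromo-6-methoxyphenoxy)acetate | COC(=O)COc1c(Br)c(Br)cc(Br)c1OC | intermediate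
11 | lithium 2-(2,3,5-tribromo-6-methoxyphenoxy)acetate | COc1c(Br)cc(Br)c(Br)c1OCC(=O)[O-].[Li+] | intermediate
12 | 2-(2,3,5-tribromo-6-methoxyphenoxy)acetic acid | COc1c(Br)cc(Br)c(Br)c1OCC(=O)O | intermediate
13 | trimethylsilyl 2-(2,3,5-tribromo-6-methoxyphenoxy)acetate | COc1c(Br)cc(Br)c(Br)c1OCC(=O)O[Si](C)(C)C | intermediate
14 | lithium enolate of trimethylsilyl ester 13 (aryloxy cis to O–Li) | COc1c(Br)cc(Br)c(Br)c1O/C=C(/O[Si](C)(C)C)[O-].[Li+] | intermediate
15 | 1,1-bis(trimethylsilyloxy)-2-(2,3,5-tribromo-6-methoxyphenoxy)ethene | COc1c(Br)cc(Br)c(Br)c1OC=C(O[Si](C)(C)C)O[Si](C)(C)C | intermediate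
16 | 3,5-dibromo-2-pyrone (3,5-dibromo-2H-pyran-2-one) | O=C1OC=C(Br)C=C1Br | starting material
17 | 4,7-dibromo-6-(2,3,5-tribromo-6-methoxyphenoxy)-5,5-bis(trimethylsilyloxy)-2-oxabicyclo[2.2.2]oct-7-en-3-one (racemic, one diastereomer drawn) | COc1c(Br)cc(Br)c(Br)c1O[C@@H]2C(O[Si](C)(C)C)(O[Si](C)(C)C)[C@]3(Br)C=C(Br)[C@H]2OC3=O | intermediate
18 | 2,4-dibromo-6-(2,3,5-tribromo-6-methoxyphenoxy)-1,1-bis(trimethylsilyloxy)cyclohexa-2,4-diene (racemic) | COc1c(Br)cc(Br)c(Br)c1O[C@@H]2C(O[Si](C)(C)C)(O[Si](C)(C)C)C(Br)=CC(Br)=C2 | intermediate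
19 | [2,4-dibromo-6-(2,3,5-tribromo-6-methoxyphenoxy)phenoxy]trimethylsilane | COc1c(Br)cc(Br)c(Br)c1Oc1cc(Br)cc(Br)c1O[Si](C)(C)C | intermediate
20 | 2,4-dibromo-6-(2,3,5-tribromo-6-methoxyphenoxy)phenol | COc1c(Br)cc(Br)c(Br)c1Oc1cc(Br)cc(Br)c1O | target

**Summary**

Total step count: 7.
Longest linear sequence: 6 steps (1 → 2 → 8 → 10 → 12 → 15 → 20; the branch from 3 through 5 is equally long).

**Steps most likely to fail**

Step 3. What may go wrong: the two new bonds form with the opposite orientation, the nucleophilic CH carbon joining the diene terminus next to C4–H, which would exchange the positions of the glycolate oxygen and the silyloxy group on ring A. The fallback sets out from 2 and comes back at 10. It changes the two-carbon partner so that this opposite orientation becomes the productive one, and adds the acetate arm afterwards by O-alkylation. Methyl methoxyacetate (COCC(=O)OC) is deprotonated with LiN(i-Pr)2 at −78 °C to the chelated lithium (E)-1,2-dimethoxyethenolate F1 and silylated with TBSCl/DMPU to (Z)-tert-butyl[(1,2-dimethoxyethenyl)oxy]dimethylsilane F2. F2 and 2 in toluene should give the bridged sulfone 1,2,4-tribromo-6-(tert-butyldimethylsilyloxy)-5,6-dimethoxy-7-thiabicyclo[2.2.1]hept-2-ene 7,7-dioxide F3, which loses SO2 to 1,2,4-tribromo-6-(tert-butyldimethylsilyloxy)-5,6-dimethoxycyclohexa-1,3-diene F4, and elimination of methanol gives tert-butyl(dimethyl)(2,3,5-tribromo-6-methoxyphenoxy)silane F5, with methoxy on C2 and silyloxy on C1. CsF and methyl bromoacetate (COC(=O)CBr) in DMF then release caesium 2,3,5-tribromo-6-methoxyphenolate F6 and alkylate it on oxygen to give 10.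

Step 7. What may go wrong: the hindered, trisubstituted ketene acetal is protonated or desilylated faster than it adds to the pyrone, or adds with the wrong orientation. This fallback also covers a failure of the enolisation in step 6, since it leaves the route before that step. It sets out from 12 and comes back at 20, and it attaches ring B as a ready-made benzene ring by nucleophilic aromatic substitution. Oxidative decarboxylation of 12 with Pb(OAc)4 (Cu(OAc)2 cat., pyridine, benzene, 80 °C) gives (2,3,5-tribromo-6-methoxyphenoxy)methyl acetate F7, and K2CO3 in methanol releases 2,3,5-tribromo-6-methoxyphenol F8. F8 displaces fluoride from 2-fluorobenzaldehyde (O=Cc1ccccc1F; K2CO3, DMAc, 130 °C) to give 2-(2,3,5-tribromo-6-methoxyphenoxy)benzaldehyde F9. Baeyer–Villiger oxidation with mCPBA in CH2Cl2 gives 2-(2,3,5-tribromo-6-methoxyphenoxy)phenyl formate F10, and methanolysis (K2CO3, MeOH) gives 2-(2,3,5-tribromo-6-methoxyphenoxy)phenol F11. Br2 (2 equiv) in AcOH should then brominate ortho and para to the free hydroxyl, ring A being fully deactivated, to give 20.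

Step 1. What may go wrong: the strongly deactivated sulfur is oxidised incompletely, or the sulfone decomposes or dimerises under the acidic oxidising conditions. The fallback sets out from 1 and comes back at 2. It oxidises a silylated, more electron-rich thiophene and restores the α-bromines afterwards. Bromine–lithium exchange at both α-positions of 1 (n-BuLi, 2 equiv, THF, −78 °C) gives 3-bromo-2,5-dilithiothiophene F12, which TMSCl converts to 3-bromo-2,5-bis(trimethylsilyl)thiophene F13. mCPBA in CH2Cl2 oxidises F13 to 3-bromo-2,5-bis(trimethylsilyl)thiophene 1,1-dioxide F14, and Br2 with AgBF4 in CH2Cl2 at 0 °C replaces both silyl groups by bromine (ipso-bromodesilylation) to give 2.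

**Further compounds**

F1 | step 3 | lithium (E)-1,2-dimethoxyethenolate | CO/C=C(/OC)[O-].[Li+]
F2 | step 3 | (Z)-tert-butyl[(1,2-dimethoxyethenyl)oxy]dimethylsilane | CO/C=C(/OC)O[Si](C)(C)C(C)(C)C
F3 | step 3 | 1,2,4-tribromo-6-(tert-butyldimethylsilyloxy)-5,6-dimethoxy-7-thiabicyclo[2.2.1]hept-2-ene 7,7-dioxide | CO[C@@H]1[C@](OC)(O[Si](C)(C)C(C)(C)C)[C@]2(Br)C(Br)=C[C@@]1(Br)S2(=O)=O
F4 | step 3 | 1,2,4-tribromo-6-(tert-butyldimethylsilyloxy)-5,6-dimethoxycyclohexa-1,3-diene | CO[C@@H]1[C@](OC)(O[Si](C)(C)C(C)(C)C)C(Br)=C(Br)C=C1Br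
F5 | step 3 | tert-butyl(dimethyl)(2,3,5-tribromo-6-methoxyphenoxy)silane | COc1c(Br)cc(Br)c(Br)c1O[Si](C)(C)C(C)(C)C
F6 | step 3 | caesium 2,3,5-tribromo-6-methoxyphenolate | COc1c(Br)cc(Br)c(Br)c1[O-].[Cs+]
F7 | step 7 | (2,3,5-tribromo-6-methoxyphenoxy)methyl acetate | COc1c(Br)cc(Br)c(Br)c1OCOC(C)=O
F8 | step 7 | 2,3,5-tribromo-6-methoxyphenol | COc1c(Br)cc(Br)c(Br)c1O
F9 | step 7 | 2-(2,3,5-tribromo-6-methoxyphenoxy)benzaldehyde | COc1c(Br)cc(Br)c(Br)c1Oc1ccccc1C=O
F10 | step 7 | 2-(2,3,5-tribromo-6-methoxyphenoxy)phenyl formate | COc1c(Br)cc(Br)c(Br)c1Oc1ccccc1OC=O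
F11 | step 7 | 2-(2,3,5-tribromo-6-methoxyphenoxy)phenol | COc1c(Br)cc(Br)c(Br)c1Oc1ccccc1O
F12 | step 1 | 3-bromo-2,5-dilithiothiophene | [Li]c1cc(Br)c([Li])s1
F13 | step 1 | 3-bromo-2,5-bis(trimethylsilyl)thiophene | C[Si](C)(C)c1cc(Br)c([Si](C)(C)C)s1
F14 | step 1 | 3-bromo-2,5-bis(trimethylsilyl)thiophene 1,1-dioxide | C[Si](C)(C)C1=CC(Br)=C([Si](C)(C)C)S1(=O)=O
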